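I wanted one slope.

all flasks: free catalyst 0.160 mM
- red: substrate 80.0 mM
- grey: substrate 240 mM
- amber: substrate 20.0 mM; time 8.2 min

- red run (time / min: [product] / mM): 1.6: 23.0; 3.3: 36.6; 4.9: 47.9; 6.6: 53.0; 8.2: 60.5
- grey run (time / min: [product] / mM): 1.6: 43.9; 3.3: 83.2; 4.9: 118.5; 6.6: 146.1; 8.2: 165.8

(standard deviation of a reading: 1 mM)

- the exponent of [substrate] in the starting rate at the charge of the red run (at the point where two percent of the substrate have become product) (one fixed amount of product, the same in the runs compared)
- product in the amber run at 8.2 min, as a share of the substrate charged

- Overall: substrate -> product, with free catalyst as catalyst.
- Constant volume, constant temperature.
- The analysis sees a species whether free or bound.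
- An order is taken over about fifteen percent of the charge, up and down.

I read the red run as a passage through falling substrate. Its last stretch, from 4.9 min to 8.2 min, ran at 3.82 mM/min around 25.8 mM of substrate, which lies near the charge of the amber run, but that stretch of the red run held about 54.2 mM of product while the amber run starts with none, so I took the tail of the red run as a rough stand-in for the start of the amber run, not as a picture of it. Its first row gave 14.4 mM/min around 68.5 mM, and the slope of log rate against log substrate between those two rows came to 1.36, give or take 0.115 from the scatter; this low-end order is an apparent order, read along one run.

Setting the first row of the grey run, 27.4 mM/min around 218 mM, against the first row of the red run gave a slope of 0.558, which is lower than the low-end order. I joined the two ends on the log-substrate axis and got 0.876 at the red charge. Then I ran the power law with the low-end order forward from the amber charge, anchored on the red tail, and it gave me 60.7%.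

The forecast judged “That points to saturation” and gave an order of 0.65 and 80%, which is 19 percentage points above my share.

The simulation gave an order of 0.78 and 57.9% for the amber run.

    free catalyst + substrate ⇌ catalyst-substrate complex, settled at all times (1.540 /M)
    catalyst-substrate complex + substrate ⇌ doubly bound catalyst, settled at all times (194.0 /M)
    doubly bound catalyst → product + catalyst-substrate complex (154.8 /min)
    free catalyst + product ⇌ catalyst-product complex, settled at all times (13.20 /M)
    substrate → product (0.02472 /min)

My amber figure stood 2.8 points above the result, the forecast 22 points. Carried into the grey run, the low-end law put the passage from a quarter to half of the charge at 1.47 min, but that run took 2.78 min, so this order belongs to low substrate. In the amber run, substrate also passes into product without catalyst: with that passing taken away the run reaches 51.0% instead of 57.9%, so that passing adds 6.9 points.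

All runs stem from a simulated flask with constants of no real substance; noise was put on by code.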